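**Plan**

- Rings are lettered A to K from the 2,4,6-trihydroxyphenyl end. Every B-type ring (B, D, F, H, J; OH at C1 and C3) hangs by C5 on an oxygen flanked on both sides in the ring before it (C1–O of ring A, C2–O of a C-type ring) and carries the next ring on its own doubly flanked C2 oxygen; such oxygens are easy to alkynylate or alkylate and hard to arylate.
- The retrosynthesis cuts no aryl–oxygen bond. Each B-type ring is taken out whole through C1–C6, C4–C5 and C1–C2: first ring D (giving A–B–C ynol ether 28 and E–K cyclobutenone 73), then ring B on the left (7 + 19) and rings F, H and J on the right, back to ring K cyclobutenone 33.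
- Forward, left half: ring B is closed from ring A ethynyl ether 7 and cyclobutenone 19, which brings ring C with a dichlorovinyl ether that is then unmasked to ynol ether 28.
- Forward, right half: rings J, H and F are closed in turn from cyclobutenones 33, 51 and 62 and the benzyl-protected ynol ether 40 (rings I, G, E). After each annulation, methylation, debenzylation, carboxymethylation and ketene–ethoxyacetylene cycloaddition make the next cyclobutenone.
- The halves are joined by closing ring D (28 + 73), and BBr3 then frees all 28 hydroxyls.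
- Stereochemistry: the target has no stereocentre. C4 of the racemic cyclobutenones and every transient sp3 carbon end as aromatic carbons, and the alkene geometry of the dichlorovinyl ethers is lost in the alkynes.

Key step: step 10

Remark: 2,4,6-trimethoxyphenol, 3,4,5-trimethoxyphenol and ethoxyacetylene (solution in hexanes) are taken as commercial. All cyclobutenones are used as racemates. Dichloroacetylene is handled only as a dilute, cold THF solution under argon.

Names: ArC = 2-[(E)-1,2-dichloroethenyloxy]-3,4,5-trimethoxyphenyl, TMP = 2,4,6-trimethoxyphenyl, ArM = 6-(benzyloxy)-2,3,4-trimethoxyphenyl. In every protected oligomer ring A is TMP and ring K is 3,4,5-trimethoxyphenyl on the C2 oxygen of ring J. Each C-type ring (C, E, G, I) has OMe at C3, C4 and C5, its C1 oxygen on C2 of the B-type ring before it and its C2 oxygen on C5 of the B-type ring after it. Each B-type ring has OEt at C3 and OMe at C1 unless a free C1–OH is stated. Right-hand oligomers (I–K, G–K, E–K) are named by the group on the C1 oxygen of their leftmost C-type ring.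

**Route**

Step 1
Reactants: 1 trichloroethylene
Product: 2 dichloroacetylene (THF solution)
Conditions: KH (1.1 equiv), MeOH (0.05 equiv), THF, 0 °C → rt, argon; supernatant cannulated off KCl, titrated, kept cold and never concentrated
Reagents that add atoms: none
Why: base-induced β-elimination of HCl from trichloroethylene, with methoxide as turnover base and KH as stoichiometric base, is the known practical preparation of dichloroacetylene solutions, and one batch serves the three dichlorovinylations of the route.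

Step 2
Reactants: 3 2,4,6-trimethoxyphenol; 2 dichloroacetylene
Product: 4 2-[(E)-1,2-dichloroethenyloxy]-1,3,5-trimethoxybenzene
Conditions: 2 (1.5 equiv, THF solution), K2CO3 (0.2 equiv), DMF, 0 °C → rt
Reagents that add atoms: none
Why: the phenoxide adds to dichloroacetylene and the vinyl anion is protonated anti by further phenol (known dichlorovinylation of phenols), so the oxygen between two methoxy groups is alkenylated in a reaction that is little affected by hindrance.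

Step 3
Reactants: 4 2-[(E)-1,2-dichloroethenyloxy]-1,3,5-trimethoxybenzene
Product: 7 2-(ethynyloxy)-1,3,5-trimethoxybenzene, via chloroethynyl ether 5 (not isolated), via lithium acetylide 6 (not isolated)
Conditions: n-BuLi (2.2 equiv), Et2O, −78 → −40 °C; then MeOH, −78 °C
Reagents that add atoms: none
Why: n-BuLi eliminates HCl to the chloroalkyne, lithium–chlorine exchange gives the acetylide and methanol protonates it, the standard conversion of dichlorovinyl ethers into terminal ynol ethers.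

Step 4
Reactants: 8 3,4,5-trimethoxyphenol
Product: 9 6-hydroxy-2,3,4-trimethoxybenzaldehyde
Conditions: MgCl2, Et3N, paraformaldehyde, MeCN, reflux; 1 M HCl work-up
Reagents that add atoms: paraformaldehyde (reacts as formaldehyde), C=O
Why: Casnati–Skattebøl ortho-formylation, in which the magnesium phenoxide directs formaldehyde to the ortho carbon and a second formaldehyde oxidises the benzylic alkoxide; the two ortho positions of 8 are equivalent.

Step 5
Reactants: 9 6-hydroxy-2,3,4-trimethoxybenzaldehyde; 10 methyl bromoacetate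
Product: 11 methyl 2-(2-formyl-3,4,5-trimethoxyphenoxy)acetate
Conditions: K2CO3, DMF, rt
Reagents that add atoms: none
Why: Williamson etherification with a reactive α-bromo ester puts on the ring C C1 oxygen the two carbons that later become C2 (CH2) and C1 (carbonyl) of ring B.

Step 6
Reactants: 11 methyl 2-(2-formyl-3,4,5-trimethoxyphenoxy)acetate
Product: 13 methyl 2-(2-hydroxy-3,4,5-trimethoxyphenoxy)acetate, via aryl formate 12 (not isolated)
Conditions: mCPBA, CH2Cl2, 0 °C → rt; then K2CO3 (0.1 equiv), MeOH, 0 °C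
Reagents that add atoms: mCPBA, O=C(OO)c1cccc(Cl)c1
Why: Baeyer–Villiger (Dakin-type) oxidation, in which the electron-rich aryl group flanked by two oxygens migrates in preference to hydrogen, followed by mild methanolysis of the formate that leaves the methyl ester unchanged.

Step 7
Reactants: 13 methyl 2-(2-hydroxy-3,4,5-trimethoxyphenoxy)acetate; 2 dichloroacetylene
Product: 14 methyl 2-{2-[(E)-1,2-dichloroethenyloxy]-3,4,5-trimethoxyphenoxy}acetate
Conditions: 2 (1.5 equiv, THF solution), K2CO3 (0.2 equiv), DMF, 0 °C → rt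
Reagents that add atoms: none
Why: the same base-catalysed anti addition of a phenol to dichloroacetylene as in step 2 installs a base- and heat-stable masked ethynyl ether on the ring C C2 oxygen, the ester being inert to carbonate.

Step 8
Reactants: 14 methyl 2-{2-[(E)-1,2-dichloroethenyloxy]-3,4,5-trimethoxyphenoxy}acetate
Product: 15 2-{2-[(E)-1,2-dichloroethenyloxy]-3,4,5-trimethoxyphenoxy}acetic acid
Conditions: LiOH, THF/H2O, 0 °C → rt; then 1 M HCl to pH 3, 0 °C
Reagents that add atoms: lithium hydroxide, [Li+].[OH-]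
Why: ordinary ester saponification, which the dichlorovinyl ether should tolerate together with a brief cold acidification.

Step 9
Reactants: 15 2-{2-[(E)-1,2-dichloroethenyloxy]-3,4,5-trimethoxyphenoxy}acetic acid; 16 ethoxyacetylene
Product: 19 rac-4-{2-[(E)-1,2-dichloroethenyloxy]-3,4,5-trimethoxyphenoxy}-3-ethoxycyclobut-2-en-1-one, via acid chloride 17 (not isolated), via aryloxyketene 18 (not isolated)
Conditions: (COCl)2, DMF (cat.), CH2Cl2, 0 °C → rt, evaporate; then 16 (3 equiv), Et3N (slow addition), Et2O, 0 °C → rt; Et3N-deactivated silica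
Reagents that add atoms: none
Why: Et3N dehydrochlorinates the acid chloride to the aryloxyketene, which undergoes the known [2+2] cycloaddition with ethoxyacetylene, its carbonyl carbon bonding to the terminal alkyne carbon, to give the 3-ethoxycyclobutenone.

Step 10
Reactants: 7 2-(ethynyloxy)-1,3,5-trimethoxybenzene; 19 rac-4-(ArC-oxy)-3-ethoxycyclobut-2-en-1-one
Product: 24 trimer phenol A–B–C, via vinylketene 20 (not isolated), via vinylcyclobutenone adduct 21 (not isolated), via dienylketene 22 (not isolated), via cyclohexadienone 23 (not isolated)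
Conditions: 7 (1.3 equiv), PhMe, 80 °C then 110 °C, argon
Reagents that add atoms: none
Why: Heating opens 19 by conrotatory 4π cleavage, the aryloxy group turning outward, to vinylketene 20, whose ketene C=C adds [2+2] to ynol ether 7 with the nucleophilic terminal alkyne carbon on the ketene carbonyl carbon (ring B C1–C6) and the oxygen-bearing alkyne carbon on the ketene α-carbon (C4–C5), giving 4-vinylcyclobutenone 21. A second 4π opening gives dienylketene 22, which closes ring B by thermal disrotatory 6π electrocyclisation (C1–C2) to cyclohexadienone 23, and enolisation gives phenol 24. The closest known reaction is the Danheiser benzannulation of cyclobutenones with alkoxy- and siloxyacetylenes, which gives resorcinol monoethers in the same way. No stereocentre is created, since C4 of racemic 19 and the sp3 carbons of 21 and 23 all end as aromatic carbons. The one selectivity needed is regiochemical, the ring A oxygen at C5 meta to the new hydroxyl; it is secured by the oxygen polarisation of the ynol ether, whose β-carbon alone is nucleophilic toward the ketene carbonyl carbon, while outward rotation of the donor oxygen on C4 leaves hydrogen inside so that the 6π closure is unhindered. Both hindered oxygens arrive already bonded to their carbons (the ring A oxygen on the alkyne, the ring C oxygen on cyclobutenone C4), so neither is arylated, and the dichlorovinyl ether and aryl ethers should be inert at 110 °C.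

Step 11
Reactants: 24 trimer phenol A–B–C
Product: 25 trimer methyl ether A–B–C
Conditions: MeI, K2CO3, acetone, 40 °C
Reagents that add atoms: iodomethane, CI
Why: Williamson methylation caps the new ring B hydroxyl so that it can neither consume n-BuLi nor trap a vinylketene later, and leaves the dichlorovinyl ether untouched.

Step 12
Reactants: 25 trimer methyl ether A–B–C
Product: 28 trimer ynol ether A–B–C, via trimer chloroethynyl ether 26 (not isolated), via trimer lithium acetylide 27 (not isolated)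
Conditions: n-BuLi (2.2 equiv), THF, −78 → −40 °C; then MeOH, −78 °C
Reagents that add atoms: none
Why: the elimination, lithium–chlorine exchange and protonation of step 3 are repeated, the vinylic C–H of the dichlorovinyl ether being far more acidic at −78 °C than any ring position between two alkoxy groups.

Step 13
Reactants: 8 3,4,5-trimethoxyphenol; 29 bromoacetic acid
Product: 30 2-(3,4,5-trimethoxyphenoxy)acetic acid
Conditions: NaH (2.3 equiv), THF/DMF (4:1), 0 °C → rt; then 1 M HCl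
Reagents that add atoms: none
Why: Williamson reaction of the sodium phenoxide with sodium bromoacetate gives the aryloxyacetic acid in one step, under the conditions that are used again on the oligomeric phenols.

Step 14
Reactants: 30 2-(3,4,5-trimethoxyphenoxy)acetic acid; 16 ethoxyacetylene
Product: 33 rac-3-ethoxy-4-(3,4,5-trimethoxyphenoxy)cyclobut-2-en-1-one, via ring K acid chloride 31 (not isolated), via ring K aryloxyketene 32 (not isolated)
Conditions: (COCl)2, DMF (cat.), CH2Cl2, 0 °C → rt, evaporate; then 16 (3 equiv), Et3N (slow addition), Et2O, 0 °C → rt; Et3N-deactivated silica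
Reagents that add atoms: none
Why: ketene generation and [2+2] cycloaddition with ethoxyacetylene exactly as in step 9.

Step 15
Reactants: 9 6-hydroxy-2,3,4-trimethoxybenzaldehyde
Product: 34 6-(benzyloxy)-2,3,4-trimethoxybenzaldehyde
Conditions: BnBr, K2CO3, DMF, 50 °C
Reagents that add atoms: benzyl bromide, BrCc1ccccc1
Why: Williamson benzylation protects the future C1 oxygen of rings I, G and E with a group that survives peracid, n-BuLi at −78 °C and heat, which an acetate ester side chain would not.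

Step 16
Reactants: 34 6-(benzyloxy)-2,3,4-trimethoxybenzaldehyde
Product: 36 6-(benzyloxy)-2,3,4-trimethoxyphenol, via benzyloxy aryl formate 35 (not isolated)
Conditions: mCPBA, CH2Cl2, 0 °C → rt; then K2CO3 (0.1 equiv), MeOH, 0 °C
Reagents that add atoms: mCPBA, O=C(OO)c1cccc(Cl)c1
Why: Baeyer–Villiger (Dakin-type) oxidation of the 2,6-dialkoxybenzaldehyde with aryl migration, then methanolysis of the formate, as in step 6.

Step 17
Reactants: 36 6-(benzyloxy)-2,3,4-trimethoxyphenol; 2 dichloroacetylene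
Product: 37 1-(benzyloxy)-2-[(E)-1,2-dichloroethenyloxy]-3,4,5-trimethoxybenzene
Conditions: 2 (1.5 equiv, THF solution), K2CO3 (0.2 equiv), DMF, 0 °C → rt
Reagents that add atoms: none
Why: base-catalysed anti addition of the flanked phenol to dichloroacetylene, as in steps 2 and 7.

Step 18
Reactants: 37 1-(benzyloxy)-2-[(E)-1,2-dichloroethenyloxy]-3,4,5-trimethoxybenzene
Product: 40 1-(benzyloxy)-2-(ethynyloxy)-3,4,5-trimethoxybenzene, via benzyloxy chloroethynyl ether 38 (not isolated), via benzyloxy lithium acetylide 39 (not isolated)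
Conditions: n-BuLi (2.2 equiv), THF, −78 → −40 °C; then MeOH, −78 °C
Reagents that add atoms: none
Why: the dichlorovinyl ether to ynol ether conversion of step 3, which the aryl benzyl ether tolerates at −78 °C.

Step 19
Reactants: 40 1-(benzyloxy)-2-(ethynyloxy)-3,4,5-trimethoxybenzene; 33 rac-3-ethoxy-4-(3,4,5-trimethoxyphenoxy)cyclobut-2-en-1-one
Product: 45 I–K phenol, via ring K vinylketene 41 (not isolated), via I–K cyclobutenone adduct 42 (not isolated), via I–K dienylketene 43 (not isolated), via I–K cyclohexadienone 44 (not isolated)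
Conditions: 40 (1.5 equiv), PhMe, 80 °C then 110 °C, argon
Reagents that add atoms: none
Why: Danheiser benzannulation as in step 10, in which vinylketene 41 adds across ynol ether 40 with the same polarity-controlled regiochemistry and 4π opening, 6π electrocyclisation and enolisation build ring J between the ring I oxygen (C5) and the ring K oxygen (C2).

Step 20
Reactants: 45 I–K phenol
Product: 46 I–K benzyl ether
Conditions: MeI, K2CO3, acetone, 40 °C
Reagents that add atoms: iodomethane, CI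
Why: Williamson methylation of the ring J hydroxyl, so that the only phenol set free in the next step is the one on ring I.

Step 21
Reactants: 46 I–K benzyl ether
Product: 47 I–K ring I phenol
Conditions: H2 (1 atm), 10% Pd/C, EtOAc/MeOH, rt
Reagents that add atoms: none
Why: catalytic hydrogenolysis cleaves the benzyl ether alone, since the molecule holds only aryl methyl, aryl ethyl and diaryl ethers besides it.

Step 22
Reactants: 47 I–K ring I phenol; 29 bromoacetic acid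
Product: 48 I–K acid
Conditions: NaH (2.3 equiv), THF/DMF (4:1), 0 °C → rt; then 1 M HCl
Reagents that add atoms: none
Why: Williamson carboxymethylation as in step 13, on a phenol that has one free ortho position.

Step 23
Reactants: 48 I–K acid; 16 ethoxyacetylene
Product: 51 I–K cyclobutenone, via I–K acid chloride 49 (not isolated), via I–K aryloxyketene 50 (not isolated)
Conditions: (COCl)2, DMF (cat.), CH2Cl2, 0 °C → rt, evaporate; then 16 (5 equiv), Et3N (slow addition), Et2O/CH2Cl2, 0 °C → rt; Et3N-deactivated silica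
Reagents that add atoms: none
Why: ketene generation and [2+2] cycloaddition with ethoxyacetylene as in steps 9 and 14, all other groups being ethers.

Step 24
Reactants: 40 1-(benzyloxy)-2-(ethynyloxy)-3,4,5-trimethoxybenzene; 51 I–K cyclobutenone
Product: 56 G–K phenol, via I–K vinylketene 52 (not isolated), via G–K cyclobutenone adduct 53 (not isolated), via G–K dienylketene 54 (not isolated), via G–K cyclohexadienone 55 (not isolated)
Conditions: 40 (2 equiv), PhMe, 80 °C then 110 °C, argon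
Reagents that add atoms: none
Why: Danheiser benzannulation as in step 10, here through vinylketene 52 and building ring H between the ring G oxygen and the ring I oxygen.

Step 25
Reactants: 56 G–K phenol
Product: 57 G–K benzyl ether
Conditions: MeI, K2CO3, acetone, 40 °C
Reagents that add atoms: iodomethane, CI
Why: Williamson methylation of the ring H hydroxyl, as in step 20.

Step 26
Reactants: 57 G–K benzyl ether
Product: 58 G–K ring G phenol
Conditions: H2 (1 atm), 10% Pd/C, EtOAc/MeOH, rt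
Reagents that add atoms: none
Why: hydrogenolysis of the single benzyl ether, as in step 21.

Step 27
Reactants: 58 G–K ring G phenol; 29 bromoacetic acid
Product: 59 G–K acid
Conditions: NaH (2.3 equiv), THF/DMF (4:1), 0 °C → rt; then 1 M HCl
Reagents that add atoms: none
Why: Williamson carboxymethylation, as in steps 13 and 22.

Step 28
Reactants: 59 G–K acid; 16 ethoxyacetylene
Product: 62 G–K cyclobutenone, via G–K acid chloride 60 (not isolated), via G–K aryloxyketene 61 (not isolated)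
Conditions: (COCl)2, DMF (cat.), CH2Cl2, 0 °C → rt, evaporate; then 16 (5 equiv), Et3N (slow addition), Et2O/CH2Cl2, 0 °C → rt; Et3N-deactivated silica
Reagents that add atoms: none
Why: ketene generation and [2+2] cycloaddition with ethoxyacetylene, as in step 23.

Step 29
Reactants: 40 1-(benzyloxy)-2-(ethynyloxy)-3,4,5-trimethoxybenzene; 62 G–K cyclobutenone
Product: 67 E–K phenol, via G–K vinylketene 63 (not isolated), via E–K cyclobutenone adduct 64 (not isolated), via E–K dienylketene 65 (not isolated), via E–K cyclohexadienone 66 (not isolated)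
Conditions: 40 (2 equiv), PhMe, 80 °C then 110 °C, argon
Reagents that add atoms: none
Why: Danheiser benzannulation as in step 10, here through vinylketene 63 and building ring F between the ring E oxygen and the ring G oxygen.

Step 30
Reactants: 67 E–K phenol
Product: 68 E–K benzyl ether
Conditions: MeI, K2CO3, acetone, 40 °C
Reagents that add atoms: iodomethane, CI
Why: Williamson methylation of the ring F hydroxyl, as in step 20.

Step 31
Reactants: 68 E–K benzyl ether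
Product: 69 E–K ring E phenol
Conditions: H2 (1 atm), 10% Pd/C, EtOAc/MeOH, rt
Reagents that add atoms: none
Why: hydrogenolysis of the single benzyl ether, as in step 21.

Step 32
Reactants: 69 E–K ring E phenol; 29 bromoacetic acid
Product: 70 E–K acid
Conditions: NaH (2.3 equiv), THF/DMF (4:1), 0 °C → rt; then 1 M HCl
Reagents that add atoms: none
Why: Williamson carboxymethylation, as in steps 13 and 22.

Step 33
Reactants: 70 E–K acid; 16 ethoxyacetylene
Product: 73 E–K cyclobutenone, via E–K acid chloride 71 (not isolated), via E–K aryloxyketene 72 (not isolated)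
Conditions: (COCl)2, DMF (cat.), CH2Cl2, 0 °C → rt, evaporate; then 16 (5 equiv), Et3N (slow addition), Et2O/CH2Cl2, 0 °C → rt; Et3N-deactivated silica
Reagents that add atoms: none
Why: ketene generation and [2+2] cycloaddition with ethoxyacetylene, as in step 23.

Step 34
Reactants: 28 trimer ynol ether A–B–C; 73 E–K cyclobutenone
Product: 78 undecamer phenol A–K, via E–K vinylketene 74 (not isolated), via undecamer cyclobutenone adduct 75 (not isolated), via undecamer dienylketene 76 (not isolated), via undecamer cyclohexadienone 77 (not isolated)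
Conditions: 28 (1.5 equiv), PhMe (0.2 M), 80 °C then 110 °C, argon; excess 28 recovered
Reagents that add atoms: none
Why: Danheiser benzannulation as in step 10, here through vinylketene 74 and building ring D between the ring C oxygen (C5) and the ring E oxygen (C2), which joins the two halves into the eleven-ring chain.

Step 35
Reactants: 78 undecamer phenol A–K
Product: 79 CNP0245174.0 (target)
Conditions: BBr3 (60 equiv), CH2Cl2, −78 °C → rt; then H2O, 0 °C; reverse-phase chromatography under argon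
Reagents that add atoms: none
Why: BBr3 should cleave all 22 methyl and 5 ethyl aryl ethers by boron complexation and bromide attack at the alkyl carbon, while the diaryl ether bonds offer bromide no sp3 carbon and stay intact (standard global dealkylation of polyalkoxylated diaryl ethers).

**Compound list**

1 | trichloroethylene | ClC=C(Cl)Cl | starting material
2 | dichloroacetylene (THF solution) | ClC#CCl | intermediate
3 | 2,4,6-trimethoxyphenol | COc1cc(OC)c(O)c(OC)c1 | starting material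
4 | 2-[(E)-1,2-dichloroethenyloxy]-1,3,5-trimethoxybenzene | Cl/C=C(/Cl)Oc1c(OC)cc(OC)cc1OC | intermediate
5 | 2-(chloroethynyloxy)-1,3,5-trimethoxybenzene (not isolated) | ClC#COc1c(OC)cc(OC)cc1OC | intermediate
6 | lithium 2-(2,4,6-trimethoxyphenoxy)ethynide (not isolated) | [Li]C#COc1c(OC)cc(OC)cc1OC | intermediate
7 | 2-(ethynyloxy)-1,3,5-trimethoxybenzene (ring A ynol ether) | C#COc1c(OC)cc(OC)cc1OC | intermediate
8 | 3,4,5-trimethoxyphenol | COc1cc(O)cc(OC)c1OC | starting material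
9 | 6-hydroxy-2,3,4-trimethoxybenzaldehyde | COc1cc(O)c(C=O)c(OC)c1OC | intermediate
10 | methyl bromoacetate | COC(=O)CBr | starting material
11 | methyl 2-(2-formyl-3,4,5-trimethoxyphenoxy)acetate | COC(=O)COc1cc(OC)c(OC)c(OC)c1C=O | intermediate
12 | methyl 2-[2-(formyloxy)-3,4,5-trimethoxyphenoxy]acetate (not isolated) | COC(=O)COc1cc(OC)c(OC)c(OC)c1OC=O | intermediate
13 | methyl 2-(2-hydroxy-3,4,5-trimethoxyphenoxy)acetate | COC(=O)COc1cc(OC)c(OC)c(OC)c1O | intermediate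
14 | methyl 2-{2-[(E)-1,2-dichloroethenyloxy]-3,4,5-trimethoxyphenoxy}acetate | Cl/C=C(/Cl)Oc1c(OC)c(OC)c(OC)cc1OCC(=O)OC | intermediate
15 | 2-{2-[(E)-1,2-dichloroethenyloxy]-3,4,5-trimethoxyphenoxy}acetic acid | Cl/C=C(/Cl)Oc1c(OC)c(OC)c(OC)cc1OCC(=O)O | intermediate
16 | ethoxyacetylene | CCOC#C | starting material
17 | 2-(ArC-oxy)acetyl chloride (not isolated) | Cl/C=C(/Cl)Oc1c(OC)c(OC)c(OC)cc1OCC(=O)Cl | intermediate
18 | (ArC-oxy)ketene, 2-(ArC-oxy)ethen-1-one (not isolated) | Cl/C=C(/Cl)Oc1c(OC)c(OC)c(OC)cc1OC=C=O | intermediate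
19 | rac-4-{2-[(E)-1,2-dichloroethenyloxy]-3,4,5-trimethoxyphenoxy}-3-ethoxycyclobut-2-en-1-one | Cl/C=C(/Cl)Oc1c(OC)c(OC)c(OC)cc1OC1C(=O)C=C1OCC | intermediate
20 | vinylketene, (3Z)-4-(ArC-oxy)-3-ethoxybuta-1,3-dien-1-one (not isolated) | Cl/C=C(/Cl)Oc1c(OC)c(OC)c(OC)cc1O/C=C(OCC)/C=C=O | intermediate
21 | vinylcyclobutenone adduct, rac-4-[(Z)-2-(ArC-oxy)-1-ethoxyethenyl]-3-(TMP-oxy)cyclobut-2-en-1-one (not isolated) | Cl/C=C(/Cl)Oc1c(OC)c(OC)c(OC)cc1O/C=C(OCC)/C1C(=O)C=C1Oc1c(OC)cc(OC)cc1OC | intermediate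
22 | dienylketene, (3E,5Z)-6-(ArC-oxy)-5-ethoxy-3-(TMP-oxy)hexa-1,3,5-trien-1-one (not isolated) | Cl/C=C(/Cl)Oc1c(OC)c(OC)c(OC)cc1O/C=C(OCC)/C=C(C=C=O)/Oc1c(OC)cc(OC)cc1OC | intermediate
23 | cyclohexadienone, rac-6-(ArC-oxy)-5-ethoxy-3-(TMP-oxy)cyclohexa-2,4-dien-1-one (not isolated) | Cl/C=C(/Cl)Oc1c(OC)c(OC)c(OC)cc1OC1C(=O)C=C(C=C1OCC)Oc1c(OC)cc(OC)cc1OC | intermediate
24 | trimer phenol A–B–C, 2-{2-[(E)-1,2-dichloroethenyloxy]-3,4,5-trimethoxyphenoxy}-3-ethoxy-5-(2,4,6-trimethoxyphenoxy)phenol | Cl/C=C(/Cl)Oc1c(OC)c(OC)c(OC)cc1Oc1c(O)cc(cc1OCC)Oc1c(OC)cc(OC)cc1OC | intermediate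
25 | trimer methyl ether A–B–C (24 with ring B C1–OMe; dichlorovinyl ether on ring C) | Cl/C=C(/Cl)Oc1c(OC)c(OC)c(OC)cc1Oc1c(OC)cc(cc1OCC)Oc1c(OC)cc(OC)cc1OC | intermediate
26 | trimer chloroethynyl ether (ClC≡C–O on ring C; not isolated) | ClC#COc1c(OC)c(OC)c(OC)cc1Oc1c(OC)cc(cc1OCC)Oc1c(OC)cc(OC)cc1OC | intermediate
27 | trimer lithium acetylide (LiC≡C–O on ring C; not isolated) | [Li]C#COc1c(OC)c(OC)c(OC)cc1Oc1c(OC)cc(cc1OCC)Oc1c(OC)cc(OC)cc1OC | intermediate
28 | trimer ynol ether A–B–C (HC≡C–O on the C2 oxygen of ring C) | C#COc1c(OC)c(OC)c(OC)cc1Oc1c(OC)cc(cc1OCC)Oc1c(OC)cc(OC)cc1OC | intermediate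
29 | bromoacetic acid | OC(=O)CBr | starting material
30 | 2-(3,4,5-trimethoxyphenoxy)acetic acid | COc1cc(cc(OC)c1OC)OCC(=O)O | intermediate
31 | 2-(3,4,5-trimethoxyphenoxy)acetyl chloride (not isolated) | COc1cc(cc(OC)c1OC)OCC(=O)Cl | intermediate
32 | (3,4,5-trimethoxyphenoxy)ketene (not isolated) | COc1cc(cc(OC)c1OC)OC=C=O | intermediate
33 | rac-3-ethoxy-4-(3,4,5-trimethoxyphenoxy)cyclobut-2-en-1-one (ring K cyclobutenone) | COc1cc(cc(OC)c1OC)OC1C(=O)C=C1OCC | intermediate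
34 | 6-(benzyloxy)-2,3,4-trimethoxybenzaldehyde | COc1cc(OCc2ccccc2)c(C=O)c(OC)c1OC | intermediate
35 | 6-(benzyloxy)-2,3,4-trimethoxyphenyl formate (not isolated) | COc1cc(OCc2ccccc2)c(OC=O)c(OC)c1OC | intermediate
36 | 6-(benzyloxy)-2,3,4-trimethoxyphenol | COc1cc(OCc2ccccc2)c(O)c(OC)c1OC | intermediate
37 | 1-(benzyloxy)-2-[(E)-1,2-dichloroethenyloxy]-3,4,5-trimethoxybenzene | Cl/C=C(/Cl)Oc1c(OC)c(OC)c(OC)cc1OCc1ccccc1 | intermediate
38 | 1-(benzyloxy)-2-(chloroethynyloxy)-3,4,5-trimethoxybenzene (not isolated) | ClC#COc1c(OC)c(OC)c(OC)cc1OCc1ccccc1 | intermediate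
39 | lithium 2-[6-(benzyloxy)-2,3,4-trimethoxyphenoxy]ethynide (not isolated) | [Li]C#COc1c(OC)c(OC)c(OC)cc1OCc1ccccc1 | intermediate
40 | 1-(benzyloxy)-2-(ethynyloxy)-3,4,5-trimethoxybenzene (benzyl-protected ynol ether for rings I, G, E) | C#COc1c(OC)c(OC)c(OC)cc1OCc1ccccc1 | intermediate
41 | ring K vinylketene, (3Z)-3-ethoxy-4-(3,4,5-trimethoxyphenoxy)buta-1,3-dien-1-one (not isolated) | COc1cc(cc(OC)c1OC)O/C=C(OCC)/C=C=O | intermediate
42 | I–K cyclobutenone adduct, rac-4-[(Z)-1-ethoxy-2-(3,4,5-trimethoxyphenoxy)ethenyl]-3-(ArM-oxy)cyclobut-2-en-1-one (not isolated) | COc1cc(cc(OC)c1OC)O/C=C(OCC)/C1C(=O)C=C1Oc1c(OC)c(OC)c(OC)cc1OCc1ccccc1 | intermediate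
43 | I–K dienylketene, (3E,5Z)-5-ethoxy-3-(ArM-oxy)-6-(3,4,5-trimethoxyphenoxy)hexa-1,3,5-trien-1-one (not isolated) | COc1cc(cc(OC)c1OC)O/C=C(OCC)/C=C(C=C=O)/Oc1c(OC)c(OC)c(OC)cc1OCc1ccccc1 | intermediate
44 | I–K cyclohexadienone, rac-5-ethoxy-3-(ArM-oxy)-6-(3,4,5-trimethoxyphenoxy)cyclohexa-2,4-dien-1-one (not isolated) | COc1cc(cc(OC)c1OC)OC1C(=O)C=C(C=C1OCC)Oc1c(OC)c(OC)c(OC)cc1OCc1ccccc1 | intermediate
45 | I–K phenol, 5-[6-(benzyloxy)-2,3,4-trimethoxyphenoxy]-3-ethoxy-2-(3,4,5-trimethoxyphenoxy)phenol (ring J C1–OH free; benzyl on ring I) | COc1cc(cc(OC)c1OC)Oc1c(O)cc(cc1OCC)Oc1c(OC)c(OC)c(OC)cc1OCc1ccccc1 | intermediate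
46 | I–K benzyl ether (45 with ring J C1–OMe; benzyl on the C1 oxygen of ring I) | COc1cc(cc(OC)c1OC)Oc1c(OC)cc(cc1OCC)Oc1c(OC)c(OC)c(OC)cc1OCc1ccccc1 | intermediate
47 | I–K ring I phenol (free C1–OH on ring I) | COc1cc(cc(OC)c1OC)Oc1c(OC)cc(cc1OCC)Oc1c(OC)c(OC)c(OC)cc1O | intermediate
48 | I–K acid (HO2C–CH2 on the C1 oxygen of ring I) | COc1cc(cc(OC)c1OC)Oc1c(OC)cc(cc1OCC)Oc1c(OC)c(OC)c(OC)cc1OCC(=O)O | intermediate
49 | I–K acid chloride (ClOC–CH2 on the C1 oxygen of ring I; not isolated) | COc1cc(cc(OC)c1OC)Oc1c(OC)cc(cc1OCC)Oc1c(OC)c(OC)c(OC)cc1OCC(=O)Cl | intermediate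
50 | I–K aryloxyketene (O=C=CH on the C1 oxygen of ring I; not isolated) | COc1cc(cc(OC)c1OC)Oc1c(OC)cc(cc1OCC)Oc1c(OC)c(OC)c(OC)cc1OC=C=O | intermediate
51 | I–K cyclobutenone (rac-3-ethoxy-4-oxocyclobut-2-en-1-yl on the C1 oxygen of ring I, that is a 4-aryloxy-3-ethoxycyclobut-2-en-1-one) | COc1cc(cc(OC)c1OC)Oc1c(OC)cc(cc1OCC)Oc1c(OC)c(OC)c(OC)cc1OC1C(=O)C=C1OCC | intermediate
52 | I–K vinylketene ((Z)-2-ethoxy-4-oxobuta-1,3-dienyl on the C1 oxygen of ring I; not isolated) | COc1cc(cc(OC)c1OC)Oc1c(OC)cc(cc1OCC)Oc1c(OC)c(OC)c(OC)cc1O/C=C(OCC)/C=C=O | intermediate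
53 | G–K cyclobutenone adduct (as 42, with the I–K aryl of 47 in place of 3,4,5-trimethoxyphenyl; not isolated) | COc1cc(cc(OC)c1OC)Oc1c(OC)cc(cc1OCC)Oc1c(OC)c(OC)c(OC)cc1O/C=C(OCC)/C1C(=O)C=C1Oc1c(OC)c(OC)c(OC)cc1OCc1ccccc1 | intermediate
54 | G–K dienylketene (as 43, same replacement; not isolated) | COc1cc(cc(OC)c1OC)Oc1c(OC)cc(cc1OCC)Oc1c(OC)c(OC)c(OC)cc1O/C=C(OCC)/C=C(C=C=O)/Oc1c(OC)c(OC)c(OC)cc1OCc1ccccc1 | intermediate
55 | G–K cyclohexadienone (as 44, same replacement; not isolated) | COc1cc(cc(OC)c1OC)Oc1c(OC)cc(cc1OCC)Oc1c(OC)c(OC)c(OC)cc1OC1C(=O)C=C(C=C1OCC)Oc1c(OC)c(OC)c(OC)cc1OCc1ccccc1 | intermediate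
56 | G–K phenol (ring H C1–OH free; benzyl on the C1 oxygen of ring G) | COc1cc(cc(OC)c1OC)Oc1c(OC)cc(cc1OCC)Oc1c(OC)c(OC)c(OC)cc1Oc1c(O)cc(cc1OCC)Oc1c(OC)c(OC)c(OC)cc1OCc1ccccc1 | intermediate
57 | G–K benzyl ether (ring H C1–OMe; benzyl on the C1 oxygen of ring G) | COc1cc(cc(OC)c1OC)Oc1c(OC)cc(cc1OCC)Oc1c(OC)c(OC)c(OC)cc1Oc1c(OC)cc(cc1OCC)Oc1c(OC)c(OC)c(OC)cc1OCc1ccccc1 | intermediate
58 | G–K ring G phenol (free C1–OH on ring G) | COc1cc(cc(OC)c1OC)Oc1c(OC)cc(cc1OCC)Oc1c(OC)c(OC)c(OC)cc1Oc1c(OC)cc(cc1OCC)Oc1c(OC)c(OC)c(OC)cc1O | intermediate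
59 | G–K acid (HO2C–CH2 on the C1 oxygen of ring G) | COc1cc(cc(OC)c1OC)Oc1c(OC)cc(cc1OCC)Oc1c(OC)c(OC)c(OC)cc1Oc1c(OC)cc(cc1OCC)Oc1c(OC)c(OC)c(OC)cc1OCC(=O)O | intermediate
60 | G–K acid chloride (not isolated) | COc1cc(cc(OC)c1OC)Oc1c(OC)cc(cc1OCC)Oc1c(OC)c(OC)c(OC)cc1Oc1c(OC)cc(cc1OCC)Oc1c(OC)c(OC)c(OC)cc1OCC(=O)Cl | intermediate
61 | G–K aryloxyketene (not isolated) | COc1cc(cc(OC)c1OC)Oc1c(OC)cc(cc1OCC)Oc1c(OC)c(OC)c(OC)cc1Oc1c(OC)cc(cc1OCC)Oc1c(OC)c(OC)c(OC)cc1OC=C=O | intermediate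
62 | G–K cyclobutenone (rac 4-aryloxy-3-ethoxycyclobut-2-en-1-one on the C1 oxygen of ring G) | COc1cc(cc(OC)c1OC)Oc1c(OC)cc(cc1OCC)Oc1c(OC)c(OC)c(OC)cc1Oc1c(OC)cc(cc1OCC)Oc1c(OC)c(OC)c(OC)cc1OC1C(=O)C=C1OCC | intermediate
63 | G–K vinylketene ((Z)-2-ethoxy-4-oxobuta-1,3-dienyl on the C1 oxygen of ring G; not isolated) | COc1cc(cc(OC)c1OC)Oc1c(OC)cc(cc1OCC)Oc1c(OC)c(OC)c(OC)cc1Oc1c(OC)cc(cc1OCC)Oc1c(OC)c(OC)c(OC)cc1O/C=C(OCC)/C=C=O | intermediate
64 | E–K cyclobutenone adduct (as 42, with the G–K aryl of 58 in place of 3,4,5-trimethoxyphenyl; not isolated) | COc1cc(cc(OC)c1OC)Oc1c(OC)cc(cc1OCC)Oc1c(OC)c(OC)c(OC)cc1Oc1c(OC)cc(cc1OCC)Oc1c(OC)c(OC)c(OC)cc1O/C=C(OCC)/C1C(=O)C=C1Oc1c(OC)c(OC)c(OC)cc1OCc1ccccc1 | intermediate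
65 | E–K dienylketene (as 43, same replacement; not isolated) | COc1cc(cc(OC)c1OC)Oc1c(OC)cc(cc1OCC)Oc1c(OC)c(OC)c(OC)cc1Oc1c(OC)cc(cc1OCC)Oc1c(OC)c(OC)c(OC)cc1O/C=C(OCC)/C=C(C=C=O)/Oc1c(OC)c(OC)c(OC)cc1OCc1ccccc1 | intermediate
66 | E–K cyclohexadienone (as 44, same replacement; not isolated) | COc1cc(cc(OC)c1OC)Oc1c(OC)cc(cc1OCC)Oc1c(OC)c(OC)c(OC)cc1Oc1c(OC)cc(cc1OCC)Oc1c(OC)c(OC)c(OC)cc1OC1C(=O)C=C(C=C1OCC)Oc1c(OC)c(OC)c(OC)cc1OCc1ccccc1 | intermediate
67 | E–K phenol (ring F C1–OH free; benzyl on the C1 oxygen of ring E) | COc1cc(cc(OC)c1OC)Oc1c(OC)cc(cc1OCC)Oc1c(OC)c(OC)c(OC)cc1Oc1c(OC)cc(cc1OCC)Oc1c(OC)c(OC)c(OC)cc1Oc1c(O)cc(cc1OCC)Oc1c(OC)c(OC)c(OC)cc1OCc1ccccc1 | intermediate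
68 | E–K benzyl ether (ring F C1–OMe; benzyl on the C1 oxygen of ring E) | COc1cc(cc(OC)c1OC)Oc1c(OC)cc(cc1OCC)Oc1c(OC)c(OC)c(OC)cc1Oc1c(OC)cc(cc1OCC)Oc1c(OC)c(OC)c(OC)cc1Oc1c(OC)cc(cc1OCC)Oc1c(OC)c(OC)c(OC)cc1OCc1ccccc1 | intermediate
69 | E–K ring E phenol (free C1–OH on ring E) | COc1cc(cc(OC)c1OC)Oc1c(OC)cc(cc1OCC)Oc1c(OC)c(OC)c(OC)cc1Oc1c(OC)cc(cc1OCC)Oc1c(OC)c(OC)c(OC)cc1Oc1c(OC)cc(cc1OCC)Oc1c(OC)c(OC)c(OC)cc1O | intermediate
70 | E–K acid (HO2C–CH2 on the C1 oxygen of ring E) | COc1cc(cc(OC)c1OC)Oc1c(OC)cc(cc1OCC)Oc1c(OC)c(OC)c(OC)cc1Oc1c(OC)cc(cc1OCC)Oc1c(OC)c(OC)c(OC)cc1Oc1c(OC)cc(cc1OCC)Oc1c(OC)c(OC)c(OC)cc1OCC(=O)O | intermediate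
71 | E–K acid chloride (not isolated) | COc1cc(cc(OC)c1OC)Oc1c(OC)cc(cc1OCC)Oc1c(OC)c(OC)c(OC)cc1Oc1c(OC)cc(cc1OCC)Oc1c(OC)c(OC)c(OC)cc1Oc1c(OC)cc(cc1OCC)Oc1c(OC)c(OC)c(OC)cc1OCC(=O)Cl | intermediate
72 | E–K aryloxyketene (not isolated) | COc1cc(cc(OC)c1OC)Oc1c(OC)cc(cc1OCC)Oc1c(OC)c(OC)c(OC)cc1Oc1c(OC)cc(cc1OCC)Oc1c(OC)c(OC)c(OC)cc1Oc1c(OC)cc(cc1OCC)Oc1c(OC)c(OC)c(OC)cc1OC=C=O | intermediate
73 | E–K cyclobutenone (rac 4-aryloxy-3-ethoxycyclobut-2-en-1-one on the C1 oxygen of ring E) | COc1cc(cc(OC)c1OC)Oc1c(OC)cc(cc1OCC)Oc1c(OC)c(OC)c(OC)cc1Oc1c(OC)cc(cc1OCC)Oc1c(OC)c(OC)c(OC)cc1Oc1c(OC)cc(cc1OCC)Oc1c(OC)c(OC)c(OC)cc1OC1C(=O)C=C1OCC | intermediate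
74 | E–K vinylketene ((Z)-2-ethoxy-4-oxobuta-1,3-dienyl on the C1 oxygen of ring E; not isolated) | COc1cc(cc(OC)c1OC)Oc1c(OC)cc(cc1OCC)Oc1c(OC)c(OC)c(OC)cc1Oc1c(OC)cc(cc1OCC)Oc1c(OC)c(OC)c(OC)cc1Oc1c(OC)cc(cc1OCC)Oc1c(OC)c(OC)c(OC)cc1O/C=C(OCC)/C=C=O | intermediate
75 | undecamer cyclobutenone adduct (as 21, with the E–K aryl of 69 in place of ArC and the A–B–C aryl of 28 in place of TMP; not isolated) | COc1cc(cc(OC)c1OC)Oc1c(OC)cc(cc1OCC)Oc1c(OC)c(OC)c(OC)cc1Oc1c(OC)cc(cc1OCC)Oc1c(OC)c(OC)c(OC)cc1Oc1c(OC)cc(cc1OCC)Oc1c(OC)c(OC)c(OC)cc1O/C=C(OCC)/C1C(=O)C=C1Oc1c(OC)c(OC)c(OC)cc1Oc1c(OC)cc(cc1OCC)Oc1c(OC)cc(OC)cc1OC | intermediate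
76 | undecamer dienylketene (as 22, same replacements; not isolated) | COc1cc(cc(OC)c1OC)Oc1c(OC)cc(cc1OCC)Oc1c(OC)c(OC)c(OC)cc1Oc1c(OC)cc(cc1OCC)Oc1c(OC)c(OC)c(OC)cc1Oc1c(OC)cc(cc1OCC)Oc1c(OC)c(OC)c(OC)cc1O/C=C(OCC)/C=C(C=C=O)/Oc1c(OC)c(OC)c(OC)cc1Oc1c(OC)cc(cc1OCC)Oc1c(OC)cc(OC)cc1OC | intermediate
77 | undecamer cyclohexadienone (as 23, same replacements; not isolated) | COc1cc(cc(OC)c1OC)Oc1c(OC)cc(cc1OCC)Oc1c(OC)c(OC)c(OC)cc1Oc1c(OC)cc(cc1OCC)Oc1c(OC)c(OC)c(OC)cc1Oc1c(OC)cc(cc1OCC)Oc1c(OC)c(OC)c(OC)cc1OC1C(=O)C=C(C=C1OCC)Oc1c(OC)c(OC)c(OC)cc1Oc1c(OC)cc(cc1OCC)Oc1c(OC)cc(OC)cc1OC | intermediate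
78 | undecamer phenol A–K (ring D C1–OH free and C3–OEt; 22 OMe and 5 OEt in all) | COc1cc(cc(OC)c1OC)Oc1c(OC)cc(cc1OCC)Oc1c(OC)c(OC)c(OC)cc1Oc1c(OC)cc(cc1OCC)Oc1c(OC)c(OC)c(OC)cc1Oc1c(OC)cc(cc1OCC)Oc1c(OC)c(OC)c(OC)cc1Oc1c(O)cc(cc1OCC)Oc1c(OC)c(OC)c(OC)cc1Oc1c(OC)cc(cc1OCC)Oc1c(OC)cc(OC)cc1OC | intermediate
79 | CNP0245174.0, the free eleven-ring polyphenol with 28 hydroxyls | Oc1cc(O)c(Oc2cc(O)c(Oc3cc(O)c(O)c(O)c3Oc3cc(O)c(Oc4cc(O)c(O)c(O)c4Oc4cc(O)c(Oc5cc(O)c(O)c(O)c5Oc5cc(O)c(Oc6cc(O)c(O)c(O)c6Oc6cc(O)c(Oc7cc(O)c(O)c(O)c7)c(O)c6)c(O)c5)c(O)c4)c(O)c3)c(O)c2)c(O)c1 | target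

**Count and risks**

Total step count: 35. Longest linear sequence: 22 steps (step 4, steps 15 to 33, then 34 and 35, from 3,4,5-trimethoxyphenol 8).

Steps most likely to fail:

Step 34. Two large partners meet at modest concentration, so capture of the heptamer vinylketene by the trimer ynol ether may be slower than ketene dimerisation or acylation of the product phenol by the ketene. The fallback sets out from cyclobutenone 73 and lets the large fragment meet only small partners used in excess, so that ring A enters last. Heating 73 with ynol ether 40 (3 equiv) in toluene would give the nonamer phenol C–K F1 (ring D hydroxyl free, benzyl on ring C). MeI and K2CO3 would give the nonamer benzyl ether F2, hydrogenolysis (H2, Pd/C) the nonamer ring C phenol F3, and bromoacetic acid 29 with NaH the nonamer acid F4. Oxalyl chloride, then Et3N and ethoxyacetylene 16, would give the nonamer cyclobutenone F5. Heating F5 with ring A ynol ether 7 (5 equiv) would close ring B and give the undecamer phenol with free ring B hydroxyl F6, which differs from 78 only in which B-type ring keeps its hydroxyl. BBr3 as in step 35 would then come back to the route at 79.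

Step 33. The ketene from the seven-ring acid chloride may self-condense or acylate one of its own electron-rich rings faster than it adds to ethoxyacetylene, and the vinylogous ester may hydrolyse during isolation. The fallback sets out from acid 70 by way of its chloride 71 and avoids the cyclobutenone. Acylation of magnesium ethyl malonate (KO2CCH2CO2Et, MgCl2, Et3N, MeCN) with loss of CO2 would give the E–K β-keto ester F7. Triethyl orthoformate with catalytic TsOH in EtOH would give the E–K enol ether ester F8, LiOH the E–K enol ether acid F9, and oxalyl chloride the E–K enol ether acid chloride F10. Et3N added slowly to F10 and ynol ether 28 in toluene at 0 °C would generate vinylketene 74 directly by 1,4-dehydrochlorination, and warming to 110 °C would carry adduct 75 through 76 and 77 to 78, where the fallback rejoins the route.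

Step 35. Cleavage of 27 ether groups may stay incomplete at some positions, and the pyrogallol-type rings may be oxidised by air while the free polyphenol is isolated. The fallback sets out from 78. The crude product of the BBr3 treatment would not be purified but acetylated at once (Ac2O, pyridine, DMAP) to the octacosaacetate of 79 F11, which is air-stable and can be purified on silica gel, partially dealkylated material being separated and resubmitted. Methanolysis with HCl in MeOH under argon would then release 79.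

**Further compounds**

F1 | step 34 | nonamer phenol C–K (ring D C1–OH free; benzyl on the C1 oxygen of ring C) | COc1cc(cc(OC)c1OC)Oc1c(OC)cc(cc1OCC)Oc1c(OC)c(OC)c(OC)cc1Oc1c(OC)cc(cc1OCC)Oc1c(OC)c(OC)c(OC)cc1Oc1c(OC)cc(cc1OCC)Oc1c(OC)c(OC)c(OC)cc1Oc1c(O)cc(cc1OCC)Oc1c(OC)c(OC)c(OC)cc1OCc1ccccc1
F2 | step 34 | nonamer benzyl ether C–K (ring D C1–OMe; benzyl on the C1 oxygen of ring C) | COc1cc(cc(OC)c1OC)Oc1c(OC)cc(cc1OCC)Oc1c(OC)c(OC)c(OC)cc1Oc1c(OC)cc(cc1OCC)Oc1c(OC)c(OC)c(OC)cc1Oc1c(OC)cc(cc1OCC)Oc1c(OC)c(OC)c(OC)cc1Oc1c(OC)cc(cc1OCC)Oc1c(OC)c(OC)c(OC)cc1OCc1ccccc1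
F3 | step 34 | nonamer ring C phenol (free C1–OH on ring C) | COc1cc(cc(OC)c1OC)Oc1c(OC)cc(cc1OCC)Oc1c(OC)c(OC)c(OC)cc1Oc1c(OC)cc(cc1OCC)Oc1c(OC)c(OC)c(OC)cc1Oc1c(OC)cc(cc1OCC)Oc1c(OC)c(OC)c(OC)cc1Oc1c(OC)cc(cc1OCC)Oc1c(OC)c(OC)c(OC)cc1O
F4 | step 34 | nonamer acid (HO2C–CH2 on the C1 oxygen of ring C) | COc1cc(cc(OC)c1OC)Oc1c(OC)cc(cc1OCC)Oc1c(OC)c(OC)c(OC)cc1Oc1c(OC)cc(cc1OCC)Oc1c(OC)c(OC)c(OC)cc1Oc1c(OC)cc(cc1OCC)Oc1c(OC)c(OC)c(OC)cc1Oc1c(OC)cc(cc1OCC)Oc1c(OC)c(OC)c(OC)cc1OCC(=O)O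
F5 | step 34 | nonamer cyclobutenone (rac 4-aryloxy-3-ethoxycyclobut-2-en-1-one on the C1 oxygen of ring C) | COc1cc(cc(OC)c1OC)Oc1c(OC)cc(cc1OCC)Oc1c(OC)c(OC)c(OC)cc1Oc1c(OC)cc(cc1OCC)Oc1c(OC)c(OC)c(OC)cc1Oc1c(OC)cc(cc1OCC)Oc1c(OC)c(OC)c(OC)cc1Oc1c(OC)cc(cc1OCC)Oc1c(OC)c(OC)c(OC)cc1OC1C(=O)C=C1OCC
F6 | step 34 | undecamer phenol A–K with ring B C1–OH free and ring D C1–OMe | COc1cc(cc(OC)c1OC)Oc1c(OC)cc(cc1OCC)Oc1c(OC)c(OC)c(OC)cc1Oc1c(OC)cc(cc1OCC)Oc1c(OC)c(OC)c(OC)cc1Oc1c(OC)cc(cc1OCC)Oc1c(OC)c(OC)c(OC)cc1Oc1c(OC)cc(cc1OCC)Oc1c(OC)c(OC)c(OC)cc1Oc1c(O)cc(cc1OCC)Oc1c(OC)cc(OC)cc1OC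
F7 | step 33 | E–K β-keto ester (EtO2C–CH2–CO–CH2 on the C1 oxygen of ring E) | COc1cc(cc(OC)c1OC)Oc1c(OC)cc(cc1OCC)Oc1c(OC)c(OC)c(OC)cc1Oc1c(OC)cc(cc1OCC)Oc1c(OC)c(OC)c(OC)cc1Oc1c(OC)cc(cc1OCC)Oc1c(OC)c(OC)c(OC)cc1OCC(=O)CC(=O)OCC
F8 | step 33 | E–K enol ether ester (ethyl (E)-4-aryloxy-3-ethoxybut-2-enoate on the C1 oxygen of ring E) | COc1cc(cc(OC)c1OC)Oc1c(OC)cc(cc1OCC)Oc1c(OC)c(OC)c(OC)cc1Oc1c(OC)cc(cc1OCC)Oc1c(OC)c(OC)c(OC)cc1Oc1c(OC)cc(cc1OCC)Oc1c(OC)c(OC)c(OC)cc1OC/C(OCC)=C\C(=O)OCC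
F9 | step 33 | E–K enol ether acid ((E)-4-aryloxy-3-ethoxybut-2-enoic acid) | COc1cc(cc(OC)c1OC)Oc1c(OC)cc(cc1OCC)Oc1c(OC)c(OC)c(OC)cc1Oc1c(OC)cc(cc1OCC)Oc1c(OC)c(OC)c(OC)cc1Oc1c(OC)cc(cc1OCC)Oc1c(OC)c(OC)c(OC)cc1OC/C(OCC)=C\C(=O)O
F10 | step 33 | E–K enol ether acid chloride ((E)-4-aryloxy-3-ethoxybut-2-enoyl chloride) | COc1cc(cc(OC)c1OC)Oc1c(OC)cc(cc1OCC)Oc1c(OC)c(OC)c(OC)cc1Oc1c(OC)cc(cc1OCC)Oc1c(OC)c(OC)c(OC)cc1Oc1c(OC)cc(cc1OCC)Oc1c(OC)c(OC)c(OC)cc1OC/C(OCC)=C\C(=O)Cl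
F11 | step 35 | octacosaacetate of 79 (all 28 phenolic hydroxyls acetylated) | CC(=O)Oc1cc(cc(OC(C)=O)c1OC(C)=O)Oc1c(OC(C)=O)cc(cc1OC(C)=O)Oc1c(OC(C)=O)c(OC(C)=O)c(OC(C)=O)cc1Oc1c(OC(C)=O)cc(cc1OC(C)=O)Oc1c(OC(C)=O)c(OC(C)=O)c(OC(C)=O)cc1Oc1c(OC(C)=O)cc(cc1OC(C)=O)Oc1c(OC(C)=O)c(OC(C)=O)c(OC(C)=O)cc1Oc1c(OC(C)=O)cc(cc1OC(C)=O)Oc1c(OC(C)=O)c(OC(C)=O)c(OC(C)=O)cc1Oc1c(OC(C)=O)cc(cc1OC(C)=O)Oc1c(OC(C)=O)cc(OC(C)=O)cc1OC(C)=O
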